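the same everywhere: starting complex 0.050 M
- birch: incoming ligand 0.037 M; leaving ligand 0.050 M; run made earlier
- larch: incoming ligand 0.056 M; leaving ligand 0.050 M; run made earlier
- flask: incoming ligand 0.0750 M; leaving ligand 0.0500 M; time 20 h

- birch (time / h: complex with one exchanged / %, starting complex / %): 0.500: 13.7, 47.0; 1.00: 20.1, 24.8; 2.50: 25.6, 5.1; 5.00: 25.7, 0.1; 12.0: 23.9, 0.1; 25.0: 20.5, 0
- larch (time / h: complex with one exchanged / %, starting complex / %): 0.500: 20.9, 41.4; 1.00: 28.2, 18.6; 2.50: 32.8, 2.5; 5.00: 31.8, 0.3; 12.0: 27.6, 0.1; 25.0: 22.3, 0.2

(standard deviation of a reading: 0.3 percentage points)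

- a reading or a percentage of leaving ligand counts all its forms, free or not

1. time, not beyond 20 h, at which the flask holds most complex with one exchanged
2. the amount of complex with one exchanged, in percent of the starting complex charged, at that time

- Start with the easy step: turn the starting complex left after 1.00 h into a mean loss rate, 1.39 h⁻¹ in birch and 1.68 h⁻¹ in larch.
- Extend that line in c(incoming ligand) to the flask, which gives 1.97 h⁻¹ and 0.352 h as the half-life of starting complex in the flask, the time in which its amount halves at that rate.
- Now count half-lives: the highest larch reading of complex with one exchanged, at 2.50 h, lies 6.07 larch half-lives from the start, and that count gives the flask 2.14 h.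
- Doubt that count: the neighbouring larch readings stand at 1.00 h and 5.00 h. Compute instead: complex with one exchanged peaks where its supply equals its loss.
- Read that loss from the late readings: 0.0113 h⁻¹ in birch and 0.0177 h⁻¹ in larch. Their ratio is 1.57 and that of c(incoming ligand) 1.51, so take a pseudo-first-order loss and scale it to 0.0238 h⁻¹ for the flask.
- Supply and amount built both carry the share of lost starting complex that becomes complex with one exchanged, which cancels, so expect the peak when starting complex is down to the ratio of the two rates: 1.21% in the flask, or 6.37 half-lives, or 2.24 h.
- Test this on birch: it gives 3.46 h, between the readings at 2.50 h and 5.00 h, which nearly agree.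
- Doubt the rate too: over 2.50 h larch averages 1.48 h⁻¹. Scaled alike, the flask's rate becomes 1.73 h⁻¹ and the peak 2.48 h. Commit to the middle, 2.36 h.
- For the amount, take highest reading over remainder: 0.346 in birch, 0.488 in larch. For the flask the straight line gives 0.630, so 38.7%. Doubt the line: proportion to c(incoming ligand) from larch gives 0.654, so 39.5%. Expect between.
- The forecast says 41.5% at 2.8 h: “the peak comes when it reaches about 1.5%, near 2.8 h”.
- The flask holds most complex with one exchanged, 37.9%, at 2.16 h, with 58.1% of side product beside it.

    starting complex + incoming ligand → leaving ligand + complex with one exchanged (k = 0.210 M⁻¹ min⁻¹)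
    complex with one exchanged + incoming ligand → leaving ligand + complex with two exchanged (k = 0.00990 M⁻¹ min⁻¹)
    complex with two exchanged + incoming ligand → leaving ligand + complex with three exchanged (k = 0.130 M⁻¹ min⁻¹)
    complex with three exchanged + incoming ligand ⇌ leaving ligand + complex with four exchanged (K = 0.160, k = 0.860 M⁻¹ min⁻¹)
    crystals ⇌ leaving ligand, rate k5*(cs5 - [leaving ligand]) while solid is left; crystals form when [leaving ligand] > cs5 (solubility = 47.0 mM, k = 5.60 min⁻¹)
    leaving ligand + starting complex → side product (k = 0.430 M⁻¹ min⁻¹)

- Put the half-life to use once more: 2.16 h is 6.14 half-lives of 0.352 h, which by that count leaves 1.42% of the starting complex, and at that time the flask holds 1.79% of it.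

The runs were computed from invented constants.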